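**Plan**
- Cuts: the p-coumarate C4–O bond comes off first. Ring B (the cycloheptene) is then cut at C6=C7 and at C8–C8a in one operation, a radical–polar (5+2) annulation in which a vinylphosphonium salt supplies C7–C8.
- Enabling feature: C8a is a fully substituted ring-fusion carbon of ring A (the cyclopentane) and can be a planar tertiary radical. C7–C8 carries no substituent, and C6 carries a methyl, so it can be a methyl ketone at the end of the chain C8a–C3a–C4–C5–C6.
- The cyclopentane precursor is cut at C4–C5 (acetone aldol) and at C3a–C8a (aldol-lactonisation of a keto acid). This leads back to (S)-terpinen-4-ol (1) by cleavage of its ring C=C bond.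
- Forward order: the cyclohexene of 1 is opened, ring A is closed as a β-lactone, the side chain is grown, ring B is closed by the key step, and the ester is attached last.
- Stereochemistry: C3 comes from 1. C3a is set by substrate control in the lactonisation (anti to isopropyl). C4 is set by D-proline. C8a is set by radical attack anti to the C3a side chain (trans fusion). The ketone and the ring fix the alkene position and geometry.

Key step: step 10

Remark: (S)-(+)-terpinen-4-ol is assumed to be bought in high enantiomeric purity; the configuration of the carbinol carbon that becomes C8a (compounds 4 to 11) is erased in step 10.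

Step 1
Reactants: 1 (S)-terpinen-4-ol
Product: 2 (S)-triethyl{[4-methyl-1-(propan-2-yl)cyclohex-3-en-1-yl]oxy}silane
Conditions: Et3SiOTf, 2,6-lutidine, CH2Cl2, 0 to 25 °C
Reagents that add atoms: triethylsilyl trifluoromethanesulfonate, CC[Si](CC)(CC)OS(=O)(=O)C(F)(F)F
Why: Silylation of a hindered tertiary alcohol with a silyl triflate; the stereocentre is untouched, and the ether keeps this hydroxyl out of the lactonisation in step 3 and the acylation in step 8.

Step 2
Reactants: 2 triethylsilyl ether of terpinen-4-ol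
Product: 3 (3S)-6-oxo-3-(propan-2-yl)-3-[(triethylsilyl)oxy]heptanoic acid
Conditions: RuCl3 hydrate (2 mol%), NaIO4 (4 equiv), CCl4/MeCN/H2O, 25 °C
Reagents that add atoms: sodium periodate, [Na+].[O-]I(=O)(=O)=O; water, O
Why: RuO4-catalysed oxidative cleavage of the trisubstituted ring alkene should give the methyl ketone and the carboxylic acid directly, with the silyl ether and the stereocentre left alone.

Step 3
Reactants: 3 keto acid
Product: 4 (1R,2R,5R)-5-methyl-2-(propan-2-yl)-2-[(triethylsilyl)oxy]-6-oxabicyclo[3.2.0]heptan-7-one (cis-fused β-lactone with the lactone ring syn to OSiEt3)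
Conditions: 2-chloro-1-methylpyridinium iodide (1.5 equiv), 4-pyrrolidinopyridine (1.5 equiv), iPr2NEt (3 equiv), CH2Cl2, 25 °C, slow addition of 3
Reagents that add atoms: none
Why: Nucleophile-catalysed aldol-lactonisation, in which the acylammonium enolate of the activated acid adds to the methyl ketone to close ring A and the alkoxide closes the β-lactone, so the cis fusion is obligatory; the new C3a centre should be set by the substrate, the lactone forming on the face syn to the silyloxy group and away from the bulkier isopropyl group.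

Step 4
Reactants: 4 bicyclic β-lactone
Product: 5 (1R,2R,3R)-2-(hydroxymethyl)-1-methyl-3-(propan-2-yl)-3-[(triethylsilyl)oxy]cyclopentan-1-ol
Conditions: LiAlH4, THF, 0 °C
Reagents that add atoms: none
Why: Hydride reduction opens the strained β-lactone at the acyl carbon and gives the 1,3-diol without touching any stereocentre or the silyl ether.

Step 5
Reactants: 5 diol
Product: 6 (1R,2R,5R)-2-hydroxy-2-methyl-5-(propan-2-yl)-5-[(triethylsilyl)oxy]cyclopentane-1-carbaldehyde
Conditions: TEMPO (10 mol%), PhI(OAc)2, CH2Cl2, 25 °C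
Reagents that add atoms: none
Why: Oxoammonium (TEMPO) oxidation is selective for the primary alcohol over the tertiary one and is non-basic, so the β-hydroxy aldehyde should neither retro-aldolise nor epimerise at C3a.

Step 6
Reactants: 6 hydroxy aldehyde; 7 acetone
Product: 8 (4S)-4-hydroxy-4-{(1R,2R,5R)-2-hydroxy-2-methyl-5-(propan-2-yl)-5-[(triethylsilyl)oxy]cyclopentyl}butan-2-one
Conditions: D-proline (30 mol%), DMSO/acetone (4:1), 25 °C
Reagents that add atoms: none
Why: Proline-catalysed direct aldol reaction, in which the acetone enamine attacks the hindered, poorly enolisable aldehyde through the carboxylic-acid-bound transition state; D-proline is the enantiomer that should deliver the (S)-carbinol at C4 (catalyst control).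

Step 7
Reactants: 8 dihydroxy ketone
Product: 9 (4S)-4-[(tert-butyldimethylsilyl)oxy]-4-{(1R,2R,5R)-2-hydroxy-2-methyl-5-(propan-2-yl)-5-[(triethylsilyl)oxy]cyclopentyl}butan-2-one
Conditions: tBuMe2SiOTf (1.1 equiv), 2,6-lutidine, CH2Cl2, −78 °C
Reagents that add atoms: tert-butyldimethylsilyl trifluoromethanesulfonate, CC(C)(C)[Si](C)(C)OS(=O)(=O)C(F)(F)F
Why: Silyl ether formation, which at low temperature should take the secondary hydroxyl well before the tertiary cyclopentanol; it removes the last acidic OH that could be acylated in step 8 or quench the ylide in step 10.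

Step 8
Reactants: 9 tertiary alcohol
Product: 10 methyl (1R,2R,3R)-2-{(1S)-1-[(tert-butyldimethylsilyl)oxy]-3-oxobutyl}-1-methyl-3-(propan-2-yl)-3-[(triethylsilyl)oxy]cyclopentyl oxalate
Conditions: ClC(O)CO2Me, Et3N, DMAP (cat.), CH2Cl2, 0 to 25 °C
Reagents that add atoms: methyl chlorooxoacetate, COC(=O)C(Cl)=O
Why: DMAP-catalysed acylation of the tertiary alcohol by the very reactive oxalyl chloride monoester gives the mixed oxalate, the standard activation of a tertiary alcohol as a radical precursor; no stereocentre is affected.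

Step 9
Reactants: 10 methyl oxalate
Product: 11 cesium 2-{[(1R,2R,3R)-2-{(1S)-1-[(tert-butyldimethylsilyl)oxy]-3-oxobutyl}-1-methyl-3-(propan-2-yl)-3-[(triethylsilyl)oxy]cyclopentyl]oxy}-2-oxoacetate
Conditions: CsOH (1.0 equiv, 1 M aq.), THF, 25 °C, 5 min; toluene azeotrope
Reagents that add atoms: cesium hydroxide, [Cs+].[OH-]
Why: Chemoselective saponification, in which one equivalent of hydroxide should cleave the unhindered methyl ester of the oxalate much faster than the tert-alkyl ester, the ketone or the silyl ethers, to give the cesium oxalate that is dried before use.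

Step 10
Reactants: 11 cesium oxalate; 12 triphenyl(vinyl)phosphonium bromide
Product: 14 tert-butyl{[(3R,3aS,4S,8aR)-6,8a-dimethyl-3-(propan-2-yl)-3-[(triethylsilyl)oxy]-1,2,3,3a,4,5,8,8a-octahydroazulen-4-yl]oxy}dimethylsilane, via phosphonium ylide 13 (not isolated)
Conditions: 12 (1.5 equiv), Ir[dF(CF3)ppy]2(dtbbpy)PF6 (2 mol%), dry degassed DMSO (0.02 M), 4 Å MS, 450 nm LEDs, 25 °C; then 50 °C
Reagents that add atoms: none
Why: Proposed new method: excited trivalent iridium oxidises the oxalate of 11, loss of two CO2 gives the tertiary C8a radical, this nucleophilic radical adds to the terminal carbon of 12 (C8–C8a bond), divalent iridium reduces the α-phosphonio radical to ylide 13, and 13 olefinates the tethered methyl ketone (C6=C7 bond) with loss of Ph3PO. The closest known reaction types are the photoredox Giese addition of tertiary alkyl cesium oxalates and the three-component radical–polar crossover olefination that joins a carboxylate-derived radical, a vinylphosphonium salt and a carbonyl compound; tethering the carbonyl turns that sequence into a (5+2) annulation, which has not been shown. The seven-membered ring closes by 7-exo-trig attack of the ylide carbon on the ketone followed by cycloreversion of the oxaphosphetane (intramolecular Wittig reaction), so the double bond can only lie between C6 and C7 and must be cis within the ring. The one new stereocentre, C8a, is set by the substrate: the planar radical is attacked on the face opposite the bulky C3a side chain, which puts C8 trans to C4 and gives the trans ring fusion, and because the carbinol configuration of 11 is erased both of its epimers would converge. The step needs radical addition to outrun hydrogen abstraction, and ylide–ketone closure to outrun protonation or enolisation; the strongly electrophilic vinylphosphonium salt, the absence of OH groups (both are silylated), the dry aprotic dilute medium and the low acidity of the ketone relative to the phosphonium salt should secure this.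

Step 11
Reactants: 14 bis-silyl ether
Product: 15 (3R,3aS,4S,8aR)-6,8a-dimethyl-3-(propan-2-yl)-1,2,3,3a,4,5,8,8a-octahydroazulene-3,4-diol (jaeschkeanadiol)
Conditions: Bu4NF, THF, 25 to 50 °C
Reagents that add atoms: none
Why: Fluoride-mediated desilylation should remove both silyl ethers under non-acidic conditions, so the tertiary allylic-free alcohol and the trisubstituted alkene are not at risk.

Step 12
Reactants: 15 jaeschkeanadiol; 16 (E)-4-acetoxycinnamic acid
Product: 18 (3R,3aS,4S,8aR)-3-hydroxy-6,8a-dimethyl-3-(propan-2-yl)-1,2,3,3a,4,5,8,8a-octahydroazulen-4-yl (2E)-3-(4-hydroxyphenyl)prop-2-enoate, via aryl acetate 17 (not isolated)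
Conditions: DCC, DMAP, CH2Cl2, 25 °C; then pyrrolidine, 0 °C
Reagents that add atoms: none
Why: Steglich esterification should acylate the secondary C4 hydroxyl only (the tertiary C3 hydroxyl is inert), with retention at C4 and the E alkene of 16 unchanged, and pyrrolidine then cleaves the aryl acetate by aminolysis far faster than it attacks the cinnamate.

**Compound list**
1 | (S)-terpinen-4-ol, (1S)-4-methyl-1-(propan-2-yl)cyclohex-3-en-1-ol | CC1=CC[C@](O)(C(C)C)CC1 | starting material
2 | (S)-triethyl{[4-methyl-1-(propan-2-yl)cyclohex-3-en-1-yl]oxy}silane | CC1=CC[C@](O[Si](CC)(CC)CC)(C(C)C)CC1 | intermediate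
3 | (3S)-6-oxo-3-(propan-2-yl)-3-[(triethylsilyl)oxy]heptanoic acid | CC(=O)CC[C@@](O[Si](CC)(CC)CC)(C(C)C)CC(=O)O | intermediate
4 | (1R,2R,5R)-5-methyl-2-(propan-2-yl)-2-[(triethylsilyl)oxy]-6-oxabicyclo[3.2.0]heptan-7-one | C[C@@]12CC[C@@](O[Si](CC)(CC)CC)(C(C)C)[C@@H]1C(=O)O2 | intermediate
5 | (1R,2R,3R)-2-(hydroxymethyl)-1-methyl-3-(propan-2-yl)-3-[(triethylsilyl)oxy]cyclopentan-1-ol | C[C@@]1(O)CC[C@@](O[Si](CC)(CC)CC)(C(C)C)[C@@H]1CO | intermediate
6 | (1R,2R,5R)-2-hydroxy-2-methyl-5-(propan-2-yl)-5-[(triethylsilyl)oxy]cyclopentane-1-carbaldehyde | C[C@@]1(O)CC[C@@](O[Si](CC)(CC)CC)(C(C)C)[C@@H]1C=O | intermediate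
7 | acetone | CC(C)=O | starting material
8 | (4S)-4-hydroxy-4-{(1R,2R,5R)-2-hydroxy-2-methyl-5-(propan-2-yl)-5-[(triethylsilyl)oxy]cyclopentyl}butan-2-one | C[C@@]1(O)CC[C@@](O[Si](CC)(CC)CC)(C(C)C)[C@@H]1[C@@H](O)CC(C)=O | intermediate
9 | (4S)-4-[(tert-butyldimethylsilyl)oxy]-4-{(1R,2R,5R)-2-hydroxy-2-methyl-5-(propan-2-yl)-5-[(triethylsilyl)oxy]cyclopentyl}butan-2-one | C[C@@]1(O)CC[C@@](O[Si](CC)(CC)CC)(C(C)C)[C@@H]1[C@@H](O[Si](C)(C)C(C)(C)C)CC(C)=O | intermediate
10 | methyl (1R,2R,3R)-2-{(1S)-1-[(tert-butyldimethylsilyl)oxy]-3-oxobutyl}-1-methyl-3-(propan-2-yl)-3-[(triethylsilyl)oxy]cyclopentyl oxalate | C[C@@]1(OC(=O)C(=O)OC)CC[C@@](O[Si](CC)(CC)CC)(C(C)C)[C@@H]1[C@@H](O[Si](C)(C)C(C)(C)C)CC(C)=O | intermediate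
11 | cesium 2-{[(1R,2R,3R)-2-{(1S)-1-[(tert-butyldimethylsilyl)oxy]-3-oxobutyl}-1-methyl-3-(propan-2-yl)-3-[(triethylsilyl)oxy]cyclopentyl]oxy}-2-oxoacetate | C[C@@]1(OC(=O)C(=O)[O-])CC[C@@](O[Si](CC)(CC)CC)(C(C)C)[C@@H]1[C@@H](O[Si](C)(C)C(C)(C)C)CC(C)=O.[Cs+] | intermediate
12 | triphenyl(vinyl)phosphonium bromide | C=C[P+](c1ccccc1)(c1ccccc1)c1ccccc1.[Br-] | starting material
13 | (4S)-4-[(tert-butyldimethylsilyl)oxy]-4-{(1S,2R,5R)-2-methyl-5-(propan-2-yl)-5-[(triethylsilyl)oxy]-2-[2-(triphenyl-λ5-phosphanylidene)ethyl]cyclopentyl}butan-2-one (phosphonium ylide, not isolated) | c1ccccc1P(=CC[C@@]2(C)CC[C@@](O[Si](CC)(CC)CC)(C(C)C)[C@@H]2[C@@H](O[Si](C)(C)C(C)(C)C)CC(C)=O)(c1ccccc1)c1ccccc1 | intermediate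
14 | tert-butyl{[(3R,3aS,4S,8aR)-6,8a-dimethyl-3-(propan-2-yl)-3-[(triethylsilyl)oxy]-1,2,3,3a,4,5,8,8a-octahydroazulen-4-yl]oxy}dimethylsilane | CC1=CC[C@@]2(C)CC[C@@](O[Si](CC)(CC)CC)(C(C)C)[C@@H]2[C@@H](O[Si](C)(C)C(C)(C)C)C1 | intermediate
15 | (3R,3aS,4S,8aR)-6,8a-dimethyl-3-(propan-2-yl)-1,2,3,3a,4,5,8,8a-octahydroazulene-3,4-diol (jaeschkeanadiol) | CC1=CC[C@@]2(C)CC[C@@](O)(C(C)C)[C@@H]2[C@@H](O)C1 | intermediate
16 | (E)-4-acetoxycinnamic acid | CC(=O)Oc1ccc(/C=C/C(=O)O)cc1 | starting material
17 | (3R,3aS,4S,8aR)-3-hydroxy-6,8a-dimethyl-3-(propan-2-yl)-1,2,3,3a,4,5,8,8a-octahydroazulen-4-yl (2E)-3-[4-(acetyloxy)phenyl]prop-2-enoate (not isolated) | CC1=CC[C@@]2(C)CC[C@@](O)(C(C)C)[C@@H]2[C@@H](OC(=O)/C=C/c2ccc(OC(C)=O)cc2)C1 | intermediate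
18 | (3R,3aS,4S,8aR)-3-hydroxy-6,8a-dimethyl-3-(propan-2-yl)-1,2,3,3a,4,5,8,8a-octahydroazulen-4-yl (2E)-3-(4-hydroxyphenyl)prop-2-enoate | CC1=CC[C@@]2(C)CC[C@@](O)(C(C)C)[C@@H]2[C@@H](OC(=O)/C=C/c2ccc(O)cc2)C1 | target

Total step count: 12. Longest linear sequence: 12 steps (1 to 18); compounds 7, 12 and 16 are bought.

**Steps most likely to fail**

Step 10 (Proposed new method). The chain may stop after the radical addition, either because the α-phosphonio radical abstracts hydrogen or because the ylide is protonated before it finds the ketone. The tertiary radical may also be reduced or dimerise before it adds. The fallback makes the two bonds one after the other by known reactions and sets out from cesium oxalate 11. Radical allylation with allyl ethyl sulfone under the same Ir[dF(CF3)ppy]2(dtbbpy)PF6 photocatalysis (addition of the C8a radical and β-fragmentation of the ethanesulfonyl radical, with the same attack anti to the side chain) should give (4S)-4-[(tert-butyldimethylsilyl)oxy]-4-{(1S,2R,5R)-2-methyl-2-(prop-2-en-1-yl)-5-(propan-2-yl)-5-[(triethylsilyl)oxy]cyclopentyl}butan-2-one F1. Wittig methylenation of its methyl ketone (Ph3P=CH2, THF) should give the diene tert-butyldimethyl{[(1S)-3-methyl-1-{(1S,2R,5R)-2-methyl-2-(prop-2-en-1-yl)-5-(propan-2-yl)-5-[(triethylsilyl)oxy]cyclopentyl}but-3-en-1-yl]oxy}silane F2. Ring-closing metathesis with the second-generation Grubbs catalyst (CH2Cl2, 40 °C) then forms the C6=C7 bond and comes back to the route at 14.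

Step 6. Catalyst and substrate may be mismatched and give poor facial selectivity at C4, and the amine may reopen the tertiary aldol of 6 by retro-aldol cleavage. The fallback uses reagent control under non-equilibrating conditions and sets out from aldehyde 6. Brown methallylation with the B-methallyldiisopinocampheylborane enantiomer that gives the (S)-carbinol (the reagent made from (+)-α-pinene, Et2O, −78 °C) should give (1R,2R,3R)-2-[(1S)-1-hydroxy-3-methylbut-3-en-1-yl]-1-methyl-3-(propan-2-yl)-3-[(triethylsilyl)oxy]cyclopentan-1-ol F3. Ozonolysis of its 1,1-disubstituted alkene (O3, CH2Cl2, −78 °C; PPh3) comes back to the route at 8.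

Step 3. The acylammonium enolate may lose silanolate by β-elimination, and the lactone may close on the face syn to isopropyl. The fallback replaces the Lewis-base-bound enolate by a chelated metal enolate and sets out from keto acid 3. Thioesterification (PhSH, DCC, DMAP) should give S-phenyl (3S)-6-oxo-3-(propan-2-yl)-3-[(triethylsilyl)oxy]heptanethioate F4. Soft enolisation of the thioester (MgBr2·OEt2, iPr2NEt, CH2Cl2) and intramolecular aldol addition through a magnesium chelate that ties the enolate oxygen to the ketone oxygen should give the cis product S-phenyl (1R,2R,5R)-2-hydroxy-2-methyl-5-(propan-2-yl)-5-[(triethylsilyl)oxy]cyclopentane-1-carbothioate F5. LiAlH4 reduction of the thioester comes back to the route at diol 5.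

**Further compounds**
F1 | step 10 | (4S)-4-[(tert-butyldimethylsilyl)oxy]-4-{(1S,2R,5R)-2-methyl-2-(prop-2-en-1-yl)-5-(propan-2-yl)-5-[(triethylsilyl)oxy]cyclopentyl}butan-2-one | C=CC[C@@]1(C)CC[C@@](O[Si](CC)(CC)CC)(C(C)C)[C@@H]1[C@@H](O[Si](C)(C)C(C)(C)C)CC(C)=O
F2 | step 10 | tert-butyldimethyl{[(1S)-3-methyl-1-{(1S,2R,5R)-2-methyl-2-(prop-2-en-1-yl)-5-(propan-2-yl)-5-[(triethylsilyl)oxy]cyclopentyl}but-3-en-1-yl]oxy}silane | C=CC[C@@]1(C)CC[C@@](O[Si](CC)(CC)CC)(C(C)C)[C@@H]1[C@@H](O[Si](C)(C)C(C)(C)C)CC(C)=C
F3 | step 6 | (1R,2R,3R)-2-[(1S)-1-hydroxy-3-methylbut-3-en-1-yl]-1-methyl-3-(propan-2-yl)-3-[(triethylsilyl)oxy]cyclopentan-1-ol | C[C@@]1(O)CC[C@@](O[Si](CC)(CC)CC)(C(C)C)[C@@H]1[C@@H](O)CC(C)=C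
F4 | step 3 | S-phenyl (3S)-6-oxo-3-(propan-2-yl)-3-[(triethylsilyl)oxy]heptanethioate | CC(=O)CC[C@@](O[Si](CC)(CC)CC)(C(C)C)CC(=O)Sc1ccccc1
F5 | step 3 | S-phenyl (1R,2R,5R)-2-hydroxy-2-methyl-5-(propan-2-yl)-5-[(triethylsilyl)oxy]cyclopentane-1-carbothioate | C[C@@]1(O)CC[C@@](O[Si](CC)(CC)CC)(C(C)C)[C@@H]1C(=O)Sc1ccccc1
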